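The closed, stirred vessel held Z with D, E and J at one temperature. The suspected steps were Z + D to X, J + E + X to Q, J + Q to G and J + E to L, and I counted in percent of the Z charged.

| setting | zeta | eta | south | north |
|---|---|---|---|---|
| Z | 0.050 M | 0.050 M | 0.050 M | 0.050 M |
| J | 0.80 equiv | 0.80 equiv | 0.800 equiv | 0.800 equiv |
| D | 0.13 mol% | 0.13 mol% | 0.13 mol% | 0.13 mol% |
| E | 0.21 mol% | 0.84 mol% | 0.42 mol% | 0.42 mol% |
| temperature | 1 °C | 15 °C | −5 °C | 20 °C |
| remark | run made earlier | run made earlier |  |  |
| time |  |  | 40 h | 40 h |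

| run | time / h | Q / % | G / % | Z / % |
|---|---|---|---|---|
| zeta | 2.50 | 0 | 0 | 97.7 |
| zeta | 8.00 | 0.9 | 0.2 | 92.3 |
| zeta | 15.0 | 2.3 | 0.1 | 85.4 |
| zeta | 20.0 | 1.6 | 0 | 81.8 |
| zeta | 30.0 | 2.4 | 1.1 | 74.2 |
| zeta | 40.0 | 2.7 | 2.8 | 66.8 |
| zeta | 50.0 | 4.0 | 4.1 | 61.8 |
| eta | 1.00 | 1.1 | 0.5 | 97.4 |
| eta | 3.00 | 1.7 | 0.4 | 91.3 |
| eta | 6.00 | 4.8 | 0.9 | 82.5 |
| eta | 8.00 | 5.6 | 2.8 | 75.7 |
| eta | 12.0 | 5.9 | 3.5 | 67.0 |
| eta | 15.0 | 6.2 | 5.3 | 60.7 |
| eta | 20.0 | 5.8 | 8.4 | 50.9 |

(readings scatter by 0.5 percentage points)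

- on the list of suspects stand: Z + D -> D + X; J + E -> L; J + Q -> G; J + E + X -> E + Q

- the flask with the highest share of Q in all that became Q or G ("all alike" if they lie within 1.5 percentage points) (south / north / all alike)
- share of Q in all that became Q or G, south
- share of Q in all that became Q or G, north

What puzzled me stood in the eta run: between 12.0 h and 20.0 h Z fell from 67.0% to 50.9%, yet Q read 5.9% and then 5.8%. It cleared once I read the flat Q as a balance, with Q made about as fast as J turned it into G. Treating that loss as pseudo-first-order, with J charged at 0.80 equiv, I set G's climb from 3.5% to 8.4% against the mean Q and got 0.105 h⁻¹, a half-life of 6.62 h at 15 °C. The last readings of zeta gave 0.0469 h⁻¹, a half-life of 14.8 h at 1 °C. Scaling between these two, I took 20.9 h for south and 4.97 h for north, this last being the half-life of Q under J at the north temperature.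

I reckoned the share of Q as the survival of Q at its mean age, and solved each end. Zeta's Q plus G still rose from 3.50% to 8.10% over its last readings, and south is colder, so I took Q there as made at a pace rising with X, which puts the mean age at a third of the time and the share at 64.2%. Eta had 8.40% of its 14.2% by 8.00 h, and north is warmer, so I put the mean birth of Q at a quarter of the time, which gives 1.52%.

The forecast, holding that “J kills E”, said 67% for south and 4% for north, with south highest.

South gave 74.1% and north 2.31%, so south held the highest share.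

    Z + D → D + X (k = 770 L mol⁻¹ h⁻¹, Ea = 57.0 kJ mol⁻¹)
    J + E → L (k = 7.10 L mol⁻¹ h⁻¹, Ea = 65.0 kJ mol⁻¹)
    J + Q → G (k = 3.70 L mol⁻¹ h⁻¹, Ea = 52.0 kJ mol⁻¹)
    J + E + X → E + Q (k = 19000 L² mol⁻² h⁻¹, Ea = 35.0 kJ mol⁻¹)
    (constants at 20 °C)

At 40.0 h south still had 40.5% of its E and north 0.00586%. Held at my half-life of 4.97 h, the 1.53% of Q that north held at 20.0 h falls to 0.0938% by the end of the run, and north had 0.173% of Q standing at 40.0 h. The same flask as north with 0.030 M of Z holds J at the same equivalents, so a half-life going inversely with J becomes 8.28 h, and that flask gave 12.2%.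

The numbers in the tables are calculated for substances that don't exist, and the scatter is random.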